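**Retrosynthetic overview**

1. Target 24 ⇐ hydrogenolysis of the nine benzyl ethers of 23 ⇐ double acylation of diphenol 21 (7-OH and 3'-OH, freed from the two methoxymethyl ethers of 20) with galloyl chloride 22; 5-OH, 4'-OH and 3-OH stay benzylated to the end.
2. Chroman 20 ⇐ alcohol 8 (C2, C3, C4 and ring B) + ortho-silylaryl triflate 16 (ring A): an aryne takes up O1 at C8a and C4 at C4a in one operation, the second bond closing ring C.
3. Enabling feature: in ring A, C4a lies between C8a (which carries O1) and C5 (which carries oxygen), so in the aryne C4a≡C8a the C5–OBn group beside the triple bond steers the alkoxide to C8a and leaves the carbanion on C4a, at six-ring distance from the CH2Cl carbon C4.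
4. 8 ⇐ Sharpless kinetic-resolution epoxidation of allylic alcohol 3 (fixes C2 and C3), chloride opening and neutral O-benzylation; 16 ⇐ C2v-symmetric 4-bromo-3,5-difluorophenol 9 by two SNAr reactions and a retro-Brook silyl shift, which places 5-OBn and 7-OMOM without any regiochemical choice.
5. Ring order: rings A and B and both galloyl rings are bought as arenes; ring C is the only ring formed (step 12).

Key step: step 12

Remark: locants C2, C3, C4, C4a, C5 to C8, C8a and O1 are those of the flavan (2-arylchromane) skeleton, with ring A the benzo ring, ring B the 2-aryl ring and ring C the pyran ring; compounds 1, 9 and 22 are taken as commercial.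

**Route**

Step 1
Reactants: 1 4-(benzyloxy)-3-hydroxybenzaldehyde
Product: 2 4-(benzyloxy)-3-(methoxymethoxy)benzaldehyde
Conditions: MeOCH2Cl, i-Pr2NEt, CH2Cl2, 0 °C to rt
Reagents that add atoms: chloromethyl methyl ether, COCCl
Why: Williamson-type O-alkylation of the phenol with an amine base should mask the 3-hydroxyl, the one to be esterified later, as an acid-labile acetal that tolerates all basic and organometallic steps.

Step 2
Reactants: 2 4-(benzyloxy)-3-(methoxymethoxy)benzaldehyde
Product: 3 rac-1-[4-(benzyloxy)-3-(methoxymethoxy)phenyl]prop-2-en-1-ol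
Conditions: CH2=CHMgBr, THF, −78 to 0 °C; then aq NH4Cl
Reagents that add atoms: vinylmagnesium bromide, C=C[Mg]Br
Why: Grignard 1,2-addition to the aldehyde should give the racemic secondary allylic alcohol needed for the kinetic resolution.

Step 3
Reactants: 3 rac-1-[4-(benzyloxy)-3-(methoxymethoxy)phenyl]prop-2-en-1-ol
Product: 4 (R)-[4-(benzyloxy)-3-(methoxymethoxy)phenyl][(S)-oxiran-2-yl]methanol
Conditions: Ti(OiPr)4 (0.1 equiv), D-(−)-diisopropyl tartrate (0.15 equiv), t-BuOOH (0.5 equiv), 4 Å molecular sieves, CH2Cl2, −20 °C, stopped near half conversion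
Reagents that add atoms: tert-butyl hydroperoxide, CC(C)(C)OO
Why: In this Sharpless kinetic resolution the titanium D-(−)-tartrate catalyst should epoxidize the (S)-alcohol much faster than its mirror image and on the alkene face that gives the erythro epoxy alcohol, so that the (R)-carbinol carbon (later C2) and the (S)-epoxide carbon (later C3) are fixed together while (R)-3 is left behind.

Step 4
Reactants: 4 (R)-[4-(benzyloxy)-3-(methoxymethoxy)phenyl][(S)-oxiran-2-yl]methanol
Product: 5 tert-butyl{(R)-[4-(benzyloxy)-3-(methoxymethoxy)phenyl][(S)-oxiran-2-yl]methoxy}dimethylsilane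
Conditions: t-BuMe2SiCl, imidazole, DMF, rt
Reagents that add atoms: tert-butyldimethylsilyl chloride, CC(C)(C)[Si](C)(C)Cl
Why: Silylation with imidazole forms no alkoxide, so the Payne rearrangement of the epoxy alcohol is avoided and the future O1 stays masked until the aryne step.

Step 5
Reactants: 5 tert-butyl{(R)-[4-(benzyloxy)-3-(methoxymethoxy)phenyl][(S)-oxiran-2-yl]methoxy}dimethylsilane
Product: 6 (1R,2R)-1-[4-(benzyloxy)-3-(methoxymethoxy)phenyl]-1-[(tert-butyldimethylsilyl)oxy]-3-chloropropan-2-ol
Conditions: LiCl, AcOH, THF, rt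
Reagents that add atoms: lithium chloride, [Li+].[Cl-]
Why: Chloride should open the terminal epoxide by SN2 attack at the unhindered CH2 carbon under buffered acid (halohydrin formation), so the oxygen-bearing stereocenter keeps its bonds and its configuration (its descriptor becomes R only through the priority of CH2Cl).

Step 6
Reactants: 6 (1R,2R)-1-[4-(benzyloxy)-3-(methoxymethoxy)phenyl]-1-[(tert-butyldimethylsilyl)oxy]-3-chloropropan-2-ol
Product: 7 {(1R,2R)-2-(benzyloxy)-1-[4-(benzyloxy)-3-(methoxymethoxy)phenyl]-3-chloropropoxy}(tert-butyl)dimethylsilane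
Conditions: 2-benzyloxy-1-methylpyridinium triflate, MgO, PhCF3, 85 °C
Reagents that add atoms: 2-benzyloxy-1-methylpyridinium trifluoromethanesulfonate, C[n+]1ccccc1OCc1ccccc1.[O-]S(=O)(=O)C(F)(F)F
Why: Thermal benzyl transfer from the neutral pyridinium salt (O-benzylation under neutral conditions) should etherify the secondary hydroxyl without the base that would close the chlorohydrin back to the epoxide.

Step 7
Reactants: 7 {(1R,2R)-2-(benzyloxy)-1-[4-(benzyloxy)-3-(methoxymethoxy)phenyl]-3-chloropropoxy}(tert-butyl)dimethylsilane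
Product: 8 (1R,2R)-2-(benzyloxy)-1-[4-(benzyloxy)-3-(methoxymethoxy)phenyl]-3-chloropropan-1-ol
Conditions: Bu4NF, THF, 0 °C; then H2O
Reagents that add atoms: none
Why: Fluoride-induced cleavage of the silyl ether should free the benzylic hydroxyl, the only acidic OH of fragment 8.

Step 8
Reactants: 9 4-bromo-3,5-difluorophenol
Product: 10 2-bromo-1,3-difluoro-5-(methoxymethoxy)benzene
Conditions: MeOCH2Cl, i-Pr2NEt, CH2Cl2, 0 °C to rt
Reagents that add atoms: chloromethyl methyl ether, COCCl
Why: Williamson-type O-alkylation should protect the phenol that becomes the 7-OH, on an arene whose two fluorines are equivalent by symmetry.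

Step 9
Reactants: 10 2-bromo-1,3-difluoro-5-(methoxymethoxy)benzene
Product: 11 1-(benzyloxy)-2-bromo-3-fluoro-5-(methoxymethoxy)benzene
Conditions: BnOH (1.0 equiv), NaH, DMF, 0 to 50 °C
Reagents that add atoms: benzyl alcohol, OCc1ccccc1
Why: Nucleophilic aromatic substitution (SNAr) by benzyloxide at one of two equivalent fluorines, activated by the ortho bromine and the meta fluorine, should stop after one substitution because the new alkoxy group deactivates the ring.

Step 10
Reactants: 11 1-(benzyloxy)-2-bromo-3-fluoro-5-(methoxymethoxy)benzene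
Product: 13 3-(benzyloxy)-2-bromo-5-(methoxymethoxy)phenol, via sulfonylethyl ether 12 (not isolated)
Conditions: HOCH2CH2SO2Me, NaH, DMF, 0 to 80 °C; then AcOH
Reagents that add atoms: 2-(methylsulfonyl)ethanol, CS(=O)(=O)CCO
Why: A second SNAr with the alkoxide of 2-(methylsulfonyl)ethanol as hydroxide surrogate, followed by E1cB loss of methyl vinyl sulfone from ether 12, should deliver the phenol ortho to bromine.

Step 11
Reactants: 13 3-(benzyloxy)-2-bromo-5-(methoxymethoxy)phenol
Product: 16 3-(benzyloxy)-5-(methoxymethoxy)-2-(trimethylsilyl)phenyl trifluoromethanesulfonate, via aryl silyl ether 14 (not isolated), via lithium silylphenoxide 15 (not isolated)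
Conditions: HN(SiMe3)2, THF, 70 °C, then evaporation; n-BuLi, THF, −78 °C; (CF3SO2)2O, −78 °C to rt
Reagents that add atoms: hexamethyldisilazane, C[Si](C)(C)N[Si](C)(C)C; trifluoromethanesulfonic anhydride, O=S(=O)(OS(=O)(=O)C(F)(F)F)C(F)(F)F
Why: O-silylation, bromine–lithium exchange and 1,3 O-to-C silyl migration (retro-Brook rearrangement) should move the silyl group to the former C–Br carbon, and triflation of the phenoxide then gives the ortho-silylaryl triflate in the usual way for 3-alkoxyaryne precursors.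

Step 12
Reactants: 8 (1R,2R)-2-(benzyloxy)-1-[4-(benzyloxy)-3-(methoxymethoxy)phenyl]-3-chloropropan-1-ol; 16 3-(benzyloxy)-5-(methoxymethoxy)-2-(trimethylsilyl)phenyl trifluoromethanesulfonate
Product: 20 (2R,3S)-3,5-bis(benzyloxy)-2-[4-(benzyloxy)-3-(methoxymethoxy)phenyl]-7-(methoxymethoxy)chromane, via potassium alkoxide 17 (not isolated), via aryne 18 (not isolated), via aryl anion 19 (not isolated)
Conditions: KH, THF, 0 °C; then 16 (1.5 equiv), KF, 18-crown-6, THF, 0 °C to rt
Reagents that add atoms: none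
Why: Proposed new method: fluoride strips the silyl group of 16 and triflate leaves to give aryne 18, the pre-formed alkoxide 17 adds to the aryne carbon meta to the benzyloxy group (the future C8a) because this puts the carbanion on C4a next to the inductively stabilising C5 oxygen (the regiochemistry known for 3-alkoxyarynes), and aryl anion 19 then displaces the primary chloride to form C4–C4a. The closest known reaction types are the annulation of arynes with reagents that carry both a nucleophile and an electrophile (addition of an oxygen nucleophile, then ring closure of the aryl anion on a tethered ester or ketone) and the Parham cyclization of ortho-metalated aryl ethers on alkyl halides; new is the sp3 C–Cl electrophile inside the aryne cascade. Ring C closes in a 6-exo-tet SN2 step at C4. No stereocenter is formed: C2 and C3 come unchanged from 8, since O1 reacts as the nucleophile and C3 only neighbours the reacting carbon. The step needs C-alkylation to outrun protonation of 19, which the aprotic medium and the fully deprotonated alcohol should secure, and it needs the alkoxide to spare its own chloride, which the slow 4-exo closure to an oxetane should secure.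

Step 13
Reactants: 20 (2R,3S)-3,5-bis(benzyloxy)-2-[4-(benzyloxy)-3-(methoxymethoxy)phenyl]-7-(methoxymethoxy)chromane
Product: 21 (2R,3S)-3,5-bis(benzyloxy)-2-[4-(benzyloxy)-3-hydroxyphenyl]chroman-7-ol
Conditions: HCl (cat.), MeOH–THF, 45 °C
Reagents that add atoms: none
Why: Acid-catalysed transacetalization to methanol should cleave both aryl methoxymethyl ethers, while the benzyl ethers, the chroman and both stereocenters are stable to these mild conditions.

Step 14
Reactants: 21 (2R,3S)-3,5-bis(benzyloxy)-2-[4-(benzyloxy)-3-hydroxyphenyl]chroman-7-ol; 22 3,4,5-tris(benzyloxy)benzoyl chloride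
Product: 23 (2R,3S)-3,5-bis(benzyloxy)-2-{4-(benzyloxy)-3-[3,4,5-tris(benzyloxy)benzoyloxy]phenyl}chroman-7-yl 3,4,5-tris(benzyloxy)benzoate
Conditions: 22 (2.4 equiv), Et3N, DMAP (cat.), CH2Cl2, 0 °C to rt
Reagents that add atoms: none
Why: DMAP-catalysed acyl transfer (Steglich-type esterification with an acid chloride) to the only two free hydroxyls, both phenols, should give the 7,3'-diester with no regiochemical choice left.

Step 15
Reactants: 23 (2R,3S)-3,5-bis(benzyloxy)-2-{4-(benzyloxy)-3-[3,4,5-tris(benzyloxy)benzoyloxy]phenyl}chroman-7-yl 3,4,5-tris(benzyloxy)benzoate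
Product: 24 catechin 7,3'-di-O-gallate
Conditions: H2 (1 atm), Pd(OH)2/C, THF–MeOH, rt
Reagents that add atoms: none
Why: Catalytic hydrogenolysis should cleave all nine benzyl ethers under neutral conditions, which leave the aryl esters in place and should not let the 3'-O-galloyl group migrate to the 4'-hydroxyl.

**Compound list**

1 | 4-(benzyloxy)-3-hydroxybenzaldehyde | O=Cc1ccc(OCc2ccccc2)c(O)c1 | starting material
2 | 4-(benzyloxy)-3-(methoxymethoxy)benzaldehyde | O=Cc1ccc(OCc2ccccc2)c(OCOC)c1 | intermediate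
3 | rac-1-[4-(benzyloxy)-3-(methoxymethoxy)phenyl]prop-2-en-1-ol | C=CC(O)c1ccc(OCc2ccccc2)c(OCOC)c1 | intermediate
4 | (R)-[4-(benzyloxy)-3-(methoxymethoxy)phenyl][(S)-oxiran-2-yl]methanol | O[C@H](c1ccc(OCc2ccccc2)c(OCOC)c1)[C@@H]1CO1 | intermediate
5 | tert-butyl{(R)-[4-(benzyloxy)-3-(methoxymethoxy)phenyl][(S)-oxiran-2-yl]methoxy}dimethylsilane | CC(C)(C)[Si](C)(C)O[C@H](c1ccc(OCc2ccccc2)c(OCOC)c1)[C@@H]1CO1 | intermediate
6 | (1R,2R)-1-[4-(benzyloxy)-3-(methoxymethoxy)phenyl]-1-[(tert-butyldimethylsilyl)oxy]-3-chloropropan-2-ol | CC(C)(C)[Si](C)(C)O[C@H](c1ccc(OCc2ccccc2)c(OCOC)c1)[C@@H](O)CCl | intermediate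
7 | {(1R,2R)-2-(benzyloxy)-1-[4-(benzyloxy)-3-(methoxymethoxy)phenyl]-3-chloropropoxy}(tert-butyl)dimethylsilane | CC(C)(C)[Si](C)(C)O[C@H](c1ccc(OCc2ccccc2)c(OCOC)c1)[C@@H](OCc1ccccc1)CCl | intermediate
8 | (1R,2R)-2-(benzyloxy)-1-[4-(benzyloxy)-3-(methoxymethoxy)phenyl]-3-chloropropan-1-ol | O[C@H](c1ccc(OCc2ccccc2)c(OCOC)c1)[C@@H](OCc1ccccc1)CCl | intermediate
9 | 4-bromo-3,5-difluorophenol | Oc1cc(F)c(Br)c(F)c1 | starting material
10 | 2-bromo-1,3-difluoro-5-(methoxymethoxy)benzene | COCOc1cc(F)c(Br)c(F)c1 | intermediate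
11 | 1-(benzyloxy)-2-bromo-3-fluoro-5-(methoxymethoxy)benzene | COCOc1cc(F)c(Br)c(OCc2ccccc2)c1 | intermediate
12 | 1-(benzyloxy)-2-bromo-5-(methoxymethoxy)-3-[2-(methylsulfonyl)ethoxy]benzene | COCOc1cc(OCCS(C)(=O)=O)c(Br)c(OCc2ccccc2)c1 | intermediate
13 | 3-(benzyloxy)-2-bromo-5-(methoxymethoxy)phenol | COCOc1cc(O)c(Br)c(OCc2ccccc2)c1 | intermediate
14 | [3-(benzyloxy)-2-bromo-5-(methoxymethoxy)phenoxy]trimethylsilane | COCOc1cc(O[Si](C)(C)C)c(Br)c(OCc2ccccc2)c1 | intermediate
15 | lithium 3-(benzyloxy)-5-(methoxymethoxy)-2-(trimethylsilyl)phenoxide | [Li+].COCOc1cc([O-])c([Si](C)(C)C)c(OCc2ccccc2)c1 | intermediate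
16 | 3-(benzyloxy)-5-(methoxymethoxy)-2-(trimethylsilyl)phenyl trifluoromethanesulfonate | COCOc1cc(OS(=O)(=O)C(F)(F)F)c([Si](C)(C)C)c(OCc2ccccc2)c1 | intermediate
17 | potassium (1R,2R)-2-(benzyloxy)-1-[4-(benzyloxy)-3-(methoxymethoxy)phenyl]-3-chloropropan-1-olate | [K+].[O-][C@H](c1ccc(OCc2ccccc2)c(OCOC)c1)[C@@H](OCc1ccccc1)CCl | intermediate
18 | 3-(benzyloxy)-5-(methoxymethoxy)benzyne | COCOC1=CC#CC(OCc2ccccc2)=C1 | intermediate
19 | potassium 2-(benzyloxy)-6-{(1R,2R)-2-(benzyloxy)-1-[4-(benzyloxy)-3-(methoxymethoxy)phenyl]-3-chloropropoxy}-4-(methoxymethoxy)benzen-1-ide | [K+].COCOc1cc(O[C@H](c2ccc(OCc3ccccc3)c(OCOC)c2)[C@@H](OCc2ccccc2)CCl)[c-]c(OCc2ccccc2)c1 | intermediate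
20 | (2R,3S)-3,5-bis(benzyloxy)-2-[4-(benzyloxy)-3-(methoxymethoxy)phenyl]-7-(methoxymethoxy)chromane | COCOc1cc(OCc2ccccc2)c2c(c1)O[C@H](c1ccc(OCc3ccccc3)c(OCOC)c1)[C@@H](OCc1ccccc1)C2 | intermediate
21 | (2R,3S)-3,5-bis(benzyloxy)-2-[4-(benzyloxy)-3-hydroxyphenyl]chroman-7-ol | Oc1cc(OCc2ccccc2)c2c(c1)O[C@H](c1ccc(OCc3ccccc3)c(O)c1)[C@@H](OCc1ccccc1)C2 | intermediate
22 | 3,4,5-tris(benzyloxy)benzoyl chloride | O=C(Cl)c1cc(OCc2ccccc2)c(OCc2ccccc2)c(OCc2ccccc2)c1 | starting material
23 | (2R,3S)-3,5-bis(benzyloxy)-2-{4-(benzyloxy)-3-[3,4,5-tris(benzyloxy)benzoyloxy]phenyl}chroman-7-yl 3,4,5-tris(benzyloxy)benzoate | O=C(Oc1cc(OCc2ccccc2)c2c(c1)O[C@H](c1ccc(OCc3ccccc3)c(OC(=O)c3cc(OCc4ccccc4)c(OCc4ccccc4)c(OCc4ccccc4)c3)c1)[C@@H](OCc1ccccc1)C2)c1cc(OCc2ccccc2)c(OCc2ccccc2)c(OCc2ccccc2)c1 | intermediate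
24 | catechin 7,3'-di-O-gallate, (2R,3S)-3,5-dihydroxy-2-[4-hydroxy-3-(3,4,5-trihydroxybenzoyloxy)phenyl]chroman-7-yl 3,4,5-trihydroxybenzoate | O=C(Oc1cc(O)c2c(c1)O[C@H](c1ccc(O)c(OC(=O)c3cc(O)c(O)c(O)c3)c1)[C@@H](O)C2)c1cc(O)c(O)c(O)c1 | target

**Step count and risks**

Total steps: 15. Longest linear sequence: 11 steps (steps 1 to 7 and 12 to 15, from 1 to 24); the ring A branch (steps 8 to 11) joins at step 12.

Steps most likely to fail:

1. Step 12 (Proposed new method). Aryl anion 19 may be protonated, or may pass its charge to the benzylic C2–H or to an O-benzyl CH2 group, before it alkylates; the alkoxide may also attack the sulfur of the triflate instead of the aryne. Either process would leave an open-chain aryl ether or unchanged alcohol in place of the chroman. The fallback uses known chemistry and sets out from 11 and 8. Bromine–lithium exchange on 11 (n-BuLi, THF, −78 °C, where the ortho-fluoroaryllithium is stable) and quenching with methyl p-toluenesulfinate should give the sulfoxide 1-(benzyloxy)-3-fluoro-5-(methoxymethoxy)-2-(p-tolylsulfinyl)benzene F1. Its sulfinyl group activates the neighbouring C–F bond, so the potassium alkoxide 17 made from 8 (KH, THF, 0 °C) should displace fluoride by SNAr and give the aryl ether 1-(benzyloxy)-3-{(1R,2R)-2-(benzyloxy)-1-[4-(benzyloxy)-3-(methoxymethoxy)phenyl]-3-chloropropoxy}-5-(methoxymethoxy)-2-(p-tolylsulfinyl)benzene F2 as a mixture of sulfur epimers. PhLi (THF, −78 °C to rt) should then effect sulfoxide–lithium exchange, and the aryllithium should close ring C on the primary chloride (Parham cyclization), which comes back to the route at 20.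

2. Step 10. The sulfonylethoxide may fragment to methyl vinyl sulfone and hydroxide faster than it substitutes the fluorine of an arene that two alkoxy groups have deactivated, so the substitution may stall. The fallback sets out from 11 and replaces the hydroxide surrogate by a robust alkoxide that can be forced. 4-Methoxybenzyl alcohol with NaH in DMF at 90 °C should give 1-(benzyloxy)-2-bromo-3-[(4-methoxybenzyl)oxy]-5-(methoxymethoxy)benzene F3, and oxidative removal of the 4-methoxybenzyl group (DDQ, CH2Cl2–H2O, rt) comes back to the route at 13.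

3. Step 3. Poor rate discrimination between the two enantiomers of this electron-rich aryl vinyl carbinol would erode the enantiomeric purity of the epoxy alcohol. The fallback sets out from 2 and fixes the carbinol center first. Catalytic asymmetric vinylation with Zn(CH=CH2)2 and the enantiomer of 3-exo-morpholinoisoborneol that delivers the (S)-alcohol should give (S)-1-[4-(benzyloxy)-3-(methoxymethoxy)phenyl]prop-2-en-1-ol F4. Its matched epoxidation (Ti(OiPr)4, D-(−)-diisopropyl tartrate, t-BuOOH in excess, CH2Cl2, −20 °C) is then only a diastereoselective step and comes back to the route at 4.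

**Further compounds**

F1 | step 12 | 1-(benzyloxy)-3-fluoro-5-(methoxymethoxy)-2-(p-tolylsulfinyl)benzene | COCOc1cc(F)c(S(=O)c2ccc(C)cc2)c(OCc2ccccc2)c1
F2 | step 12 | 1-(benzyloxy)-3-{(1R,2R)-2-(benzyloxy)-1-[4-(benzyloxy)-3-(methoxymethoxy)phenyl]-3-chloropropoxy}-5-(methoxymethoxy)-2-(p-tolylsulfinyl)benzene | COCOc1cc(O[C@H](c2ccc(OCc3ccccc3)c(OCOC)c2)[C@@H](OCc2ccccc2)CCl)c(S(=O)c2ccc(C)cc2)c(OCc2ccccc2)c1
F3 | step 10 | 1-(benzyloxy)-2-bromo-3-[(4-methoxybenzyl)oxy]-5-(methoxymethoxy)benzene | COCOc1cc(OCc2ccc(OC)cc2)c(Br)c(OCc2ccccc2)c1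
F4 | step 3 | (S)-1-[4-(benzyloxy)-3-(methoxymethoxy)phenyl]prop-2-en-1-ol | O[C@H](c1ccc(OCc2ccccc2)c(OCOC)c1)C=C
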